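## Retrosynthetic overview

1. The C3 ester is cut last, giving the 3α,4α-diol of the eudesmane core plus (3S)-3-methylpentanoic acid; the tertiary C4 hydroxyl needs no protection.
2. The cis-diol comes from osmylation of the ring A olefin of (5R,10R)-eudesma-3,7(11)-dien-8-one on the face opposite the angular methyl.
3. Both rings of that dienone close in one gold-triggered cascade from an acyclic C15 1,5-enyne bearing a 2-silyloxydiene: ring A first (C4–C5, alkyne-initiated), then ring B (C9–C10, silyl enol ether capture of the C10 cation), which also delivers the 7-isopropylidene-8-ketone.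
4. The acyclic chain is mesityl oxide alkylated by an (E)-allylic bromide, itself made from pent-3-yn-1-ol and ethyl but-2-ynoate by syn-carbocupration.

Assumption: (3S)-3-methylpentanoic acid is bought as the single enantiomer, and the ligand is defined as the enantiomer that gives the (5R,10R) series in step 7.

Eudesmane numbering (C1–C15) is used for positions in the text.

## Route

Step 1
Reactants: 1 pent-3-yn-1-ol
Product: 2 5-bromopent-2-yne
Conditions: CBr4, PPh3, CH2Cl2, 0 °C
Reagents that add atoms: carbon tetrabromide, BrC(Br)(Br)Br
Why: Appel bromination converts the primary alcohol into the bromide by SN2 displacement of the alkoxyphosphonium group and leaves the internal alkyne untouched; no stereocentre is involved.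

Step 2
Reactants: 2 5-bromopent-2-yne; 3 ethyl but-2-ynoate
Product: 5 ethyl (2E)-3-methyloct-2-en-6-ynoate, via pent-3-yn-1-ylmagnesium bromide 4 (not isolated)
Conditions: Mg, THF, 23 °C; CuBr·SMe2 (1.0 equiv), −40 °C; then 3, −78 °C; NH4Cl (aq), −78 °C
Reagents that add atoms: none
Why: The Grignard reagent is transmetalated to an organocopper species whose syn-carbocupration of the ynoate (conjugate addition) and cold protonation place the new chain trans to the ester, giving the (E)-trisubstituted olefin that later encodes the trans ring fusion.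

Step 3
Reactants: 5 ethyl (2E)-3-methyloct-2-en-6-ynoate
Product: 6 (2E)-3-methyloct-2-en-6-yn-1-ol
Conditions: i-Bu2AlH (2.2 equiv), CH2Cl2, −78 → 0 °C; Rochelle salt (aq)
Reagents that add atoms: none
Why: Aluminium hydride 1,2-reduction of the unsaturated ester gives the allylic alcohol without changing the olefin geometry or touching the alkyne.

Step 4
Reactants: 6 (2E)-3-methyloct-2-en-6-yn-1-ol
Product: 7 (2E)-1-bromo-3-methyloct-2-en-6-yne
Conditions: PBr3 (0.4 equiv), Et2O, 0 °C
Reagents that add atoms: phosphorus tribromide, BrP(Br)Br
Why: Bromide displaces the phosphite ester of the primary allylic alcohol by SN2 at 0 °C, so the primary bromide forms with the E olefin retained.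

Step 5
Reactants: 7 (2E)-1-bromo-3-methyloct-2-en-6-yne; 8 mesityl oxide (4-methylpent-3-en-2-one, 3 equiv)
Product: 10 (5E)-6-methyl-3-(propan-2-ylidene)undec-5-en-9-yn-2-one, via deconjugated isopropenyl ketone 9 (not isolated)
Conditions: KOt-Bu (1.2 equiv), THF/t-BuOH, 0 °C; then crude, DBU (0.2 equiv), CH2Cl2, 40 °C
Reagents that add atoms: none
Why: γ-Deprotonation of mesityl oxide gives the extended potassium dienolate, which is alkylated at its α-carbon by the allylic bromide (deconjugative SN2 alkylation), and DBU-mediated prototropic equilibration then returns the double bond into conjugation as the tetrasubstituted isopropylidene enone.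

Step 6
Reactants: 10 (5E)-6-methyl-3-(propan-2-ylidene)undec-5-en-9-yn-2-one
Product: 11 tert-butyl(dimethyl){[(5E)-6-methyl-3-(propan-2-ylidene)undeca-1,5-dien-9-yn-2-yl]oxy}silane
Conditions: LiN(i-Pr)2 (1.1 equiv), THF, −78 °C; then TBSOTf, −78 °C; filtration through Et3N-deactivated alumina
Reagents that add atoms: tert-butyldimethylsilyl trifluoromethanesulfonate, CC(C)(C)[Si](C)(C)OS(=O)(=O)C(F)(F)F
Why: Kinetic deprotonation of the acetyl methyl group (the α′ position) at −78 °C and O-silylation give the cross-conjugated 2-silyloxy-1,3-diene (kinetic silyl enol ether formation) rather than the vinylogous γ-dienol ether.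

Step 7
Reactants: 11 tert-butyl(dimethyl){[(5E)-6-methyl-3-(propan-2-ylidene)undeca-1,5-dien-9-yn-2-yl]oxy}silane
Product: 12 (4aR,8aR)-5,8a-dimethyl-3-(propan-2-ylidene)-3,4,4a,7,8,8a-hexahydronaphthalen-2(1H)-one [(5R,10R)-eudesma-3,7(11)-dien-8-one; trans-fused, 5α-H, 10β-CH3]
Conditions: (DTBM-MeO-BIPHEP)(AuCl)2 (3 mol %, enantiomer chosen for the 5R,10R configuration), AgSbF6 (6 mol %), i-PrOH (1.5 equiv), toluene (0.02 M), −20 → 23 °C
Reagents that add atoms: none
Why: Proposed new method: cationic monovalent gold π-activates the methyl alkyne, the (E)-trisubstituted olefin attacks its distal carbon anti to gold in a chair-like 6-endo-dig closure (ring A, C4–C5), the resulting tertiary C10 cation is alkylated by the terminal carbon of the silyloxydiene (ring B, C9–C10, Mukaiyama-type tert-alkylation of a silyl enol ether), and i-PrOH takes up the silyl group and protodeaurates C3, so that anti addition across the E olefin fixes the trans 5-H/10-CH3 relationship while the chiral digold bisphosphine selects the olefin face and hence the absolute configuration at C5 and C10; the closest known reaction types are enantioselective gold-catalysed alkyne-initiated polyene cyclisations and gold-catalysed 6-endo-dig 1,5-enyne cyclisations terminated by phenols or arenes.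

Step 8
Reactants: 12 (5R,10R)-eudesma-3,7(11)-dien-8-one
Product: 13 (4aR,5S,6R,8aR)-5,6-dihydroxy-5,8a-dimethyl-3-(propan-2-ylidene)-3,4,4a,5,6,7,8,8a-octahydronaphthalen-2(1H)-one [3α,4α-dihydroxyeudesm-7(11)-en-8-one]
Conditions: OsO4 (5 mol %), NMO (2 equiv), acetone/H2O 4:1, 23 °C
Reagents that add atoms: osmium tetroxide, O=[Os](=O)(=O)=O; N-methylmorpholine N-oxide, C[N+]1([O-])CCOCC1; water, O
Why: Upjohn dihydroxylation (concerted [3+2] syn addition of OsO4) takes place at the electron-rich trisubstituted ring A olefin rather than the electron-poor tetrasubstituted enone olefin, and from the α face opposite the axial angular methyl, which sets C3 (R) and C4 (S) as the cis 3α,4α-diol.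

Step 9
Reactants: 13 3α,4α-dihydroxyeudesm-7(11)-en-8-one; 14 (3S)-3-methylpentanoic acid (1.5 equiv)
Product: 15 (1S,2R,4aR,8aR)-1-hydroxy-1,4a-dimethyl-6-oxo-7-(propan-2-ylidene)decahydronaphthalen-2-yl (3S)-3-methylpentanoate (CNP0334363.1)
Conditions: DCC (1.6 equiv), DMAP (0.3 equiv), CH2Cl2, 0 → 23 °C
Reagents that add atoms: none
Why: Steglich esterification (acyl transfer through the acylpyridinium ion) acylates the secondary 3α-hydroxyl while the tertiary 4-hydroxyl is inert, and the β-stereocentre of the acid cannot epimerise, so all five stereocentres of the target are in place.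

## Compound list

1 | pent-3-yn-1-ol | CC#CCCO | starting material
2 | 5-bromopent-2-yne | CC#CCCBr | intermediate
3 | ethyl but-2-ynoate | CC#CC(=O)OCC | starting material
4 | pent-3-yn-1-ylmagnesium bromide | CC#CCC[Mg]Br | intermediate
5 | ethyl (2E)-3-methyloct-2-en-6-ynoate | CC#CCC/C(C)=C/C(=O)OCC | intermediate
6 | (2E)-3-methyloct-2-en-6-yn-1-ol | CC#CCC/C(C)=C/CO | intermediate
7 | (2E)-1-bromo-3-methyloct-2-en-6-yne | CC#CCC/C(C)=C/CBr | intermediate
8 | mesityl oxide (4-methylpent-3-en-2-one) | CC(=O)C=C(C)C | starting material
9 | (5E)-6-methyl-3-(prop-1-en-2-yl)undec-5-en-9-yn-2-one (racemic at C3) | CC#CCC/C(C)=C/CC(C(C)=C)C(C)=O | intermediate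
10 | (5E)-6-methyl-3-(propan-2-ylidene)undec-5-en-9-yn-2-one | CC#CCC/C(C)=C/CC(=C(C)C)C(C)=O | intermediate
11 | tert-butyl(dimethyl){[(5E)-6-methyl-3-(propan-2-ylidene)undeca-1,5-dien-9-yn-2-yl]oxy}silane | CC#CCC/C(C)=C/CC(=C(C)C)C(=C)O[Si](C)(C)C(C)(C)C | intermediate
12 | (4aR,8aR)-5,8a-dimethyl-3-(propan-2-ylidene)-3,4,4a,7,8,8a-hexahydronaphthalen-2(1H)-one | C1C[C@]2(C)CC(=O)C(=C(C)C)C[C@H]2C(C)=C1 | intermediate
13 | (4aR,5S,6R,8aR)-5,6-dihydroxy-5,8a-dimethyl-3-(propan-2-ylidene)-3,4,4a,5,6,7,8,8a-octahydronaphthalen-2(1H)-one | O[C@@H]1CC[C@]2(C)CC(=O)C(=C(C)C)C[C@H]2[C@]1(C)O | intermediate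
14 | (3S)-3-methylpentanoic acid | CC[C@H](C)CC(=O)O | starting material
15 | (1S,2R,4aR,8aR)-1-hydroxy-1,4a-dimethyl-6-oxo-7-(propan-2-ylidene)decahydronaphthalen-2-yl (3S)-3-methylpentanoate | CC[C@H](C)CC(=O)O[C@@H]1CC[C@]2(C)CC(=O)C(=C(C)C)C[C@H]2[C@]1(C)O | target

## Step count and risks

Total step count: 9. Longest linear sequence: 9 steps (1 → 15).

The three steps most likely to fail:

**Step 7 (the two-ring cascade).** The silyl dienol ether may be protodesilylated before it captures the C10 cation. Neither the level nor the sense of asymmetric induction is established for a methyl-substituted alkyne reacting in the 6-endo-dig mode. Fallback: setting out from 11, the cascade is run with the achiral complex (Ph3P)AuNTf2 (2 mol %, i-PrOH, CH2Cl2, 0 °C), which gives the racemate, that is 12 together with its mirror image (4aS,8aS)-5,8a-dimethyl-3-(propan-2-ylidene)-3,4,4a,7,8,8a-hexahydronaphthalen-2(1H)-one F1. The two are separated by preparative supercritical-fluid chromatography on an amylose tris(3,5-dimethylphenylcarbamate) phase, and the route is rejoined at 12. Absolute configuration then comes from resolution instead of catalysis. Failure of the carbon termination itself is covered by the oxygen-terminated variant given for step 6.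

**Step 5 (α-alkylation of mesityl oxide).** The dienolate can also react at the α′ carbon or at oxygen, the product can be alkylated a second time, and the conjugated/deconjugated equilibrium of an α-alkylated mesityl oxide is not strongly one-sided. Fallback: setting out from 7, pentane-2,4-dione is C-alkylated (K2CO3, acetone, reflux) to 3-[(2E)-3-methyloct-2-en-6-yn-1-yl]pentane-2,4-dione F2. Because the two acetyl groups are equivalent, enol triflation (NaH, THF, 0 °C; Tf2O, −78 °C) gives one constitutional enol triflate, 4-oxo-3-[(2E)-3-methyloct-2-en-6-yn-1-yl]pent-2-en-2-yl trifluoromethanesulfonate F3 (either enol geometry serves). Addition–elimination with LiCuMe2 (THF, −78 °C) replaces the triflate by methyl and gives the conjugated isopropylidene ketone directly. The route is rejoined at 10, two steps longer.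

**Step 6 (regioselective silyl dienol ether).** Some γ-deprotonation would give the linear dienol ether, and the hindered 2-silyloxydiene is sensitive to hydrolysis on purification. Fallback: setting out from 10, the free methyl ketone is used as the terminator. With the same chiral gold catalyst (of the appropriate handedness for F4) and no alcohol additive (toluene, 23 °C), the ketone oxygen captures the C10 cation and loss of a C9 proton protodeaurates C3. This gives the bicyclic enol ether (4aS,8aS)-5,8a-dimethyl-2-methylidene-3-(propan-2-ylidene)-3,4,4a,7,8,8a-hexahydro-2H-chromene F4. Me2AlCl (CH2Cl2, −78 °C) then ionises the tertiary C–O bond and the aluminium dienolate recloses through carbon (Ferrier-type 1,3 oxygen-to-carbon shift). The C5 stereocentre is untouched and should direct equatorial, trans-fused reclosure. The route is rejoined at 12, bypassing 11.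

## Further compounds

F1 | step 7 | (4aS,8aS)-5,8a-dimethyl-3-(propan-2-ylidene)-3,4,4a,7,8,8a-hexahydronaphthalen-2(1H)-one | C1C[C@@]2(C)CC(=O)C(=C(C)C)C[C@@H]2C(C)=C1
F2 | step 5 | 3-[(2E)-3-methyloct-2-en-6-yn-1-yl]pentane-2,4-dione | CC#CCC/C(C)=C/CC(C(C)=O)C(C)=O
F3 | step 5 | 4-oxo-3-[(2E)-3-methyloct-2-en-6-yn-1-yl]pent-2-en-2-yl trifluoromethanesulfonate | CC#CCC/C(C)=C/CC(C(C)=O)=C(C)OS(=O)(=O)C(F)(F)F
F4 | step 6 | (4aS,8aS)-5,8a-dimethyl-2-methylidene-3-(propan-2-ylidene)-3,4,4a,7,8,8a-hexahydro-2H-chromene | C1C[C@]2(C)OC(=C)C(=C(C)C)C[C@H]2C(C)=C1
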